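**Strategy.** The route rests on cutting the C7–C8 bond of ring B (C8–C7–O–C9'–C8'). The acetoxy-bearing bridgehead C8 lies next to benzylic C7 and is also tied to it through C8'–C9'–O, so C8 is read as a ring-A ketone and C7 as the CH2 of a vanillyl ether. A Norrish–Yang photocyclisation (δ-hydrogen abstraction, then 1,5-biradical coupling) forms C7–C8, closes ring B, creates the bridgehead hydroxyl and sets C7 and C8 in one operation. Its precursor is a trans-5-aryl-4-(vanillyloxymethyl)dihydrofuran-3-one, built by an auxiliary-controlled aldol reaction, carbenoid O–H insertion and epimerisation at C8'.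

Key step: step 12

Remark: lignan locants are used (C7, C7' = ArCH–O; C8 = acetoxy bridgehead; C8' = CH bridgehead; C9, C9' = OCH2). Ar = 4-(triisopropylsilyloxy)-3-methoxyphenyl, so ArCH2 is the TIPS-protected vanillyl group.

Remark: the C7' hydroxyl is carried as a TES ether through steps 8 and 9 only, because a mixed anhydride next to a free β-hydroxyl would acylate it.

Step 1
Reactants: 1 vanillin
Product: 2 4-(triisopropylsilyloxy)-3-methoxybenzaldehyde (ArCHO)
Conditions: TIPSCl, imidazole, DMF, rt
Reagents that add atoms: triisopropylsilyl chloride, CC(C)[Si](Cl)(C(C)C)C(C)C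
Why: Imidazole-mediated silylation of the phenol gives a bulky aryl silyl ether that should survive the later mild bases, the boron Lewis acid, the rhodium carbenoid and the irradiation, and that fluoride removes at the end.

Step 2
Reactants: 2 ArCHO
Product: 3 [4-(triisopropylsilyloxy)-3-methoxyphenyl]methanol (ArCH2OH)
Conditions: NaBH4, MeOH/THF, 0 °C
Reagents that add atoms: none
Why: Borohydride reduction of the aryl aldehyde to the benzylic alcohol is chemoselective and leaves the aryl silyl ether untouched.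

Step 3
Reactants: 3 ArCH2OH; 4 methyl acrylate
Product: 5 methyl 3-(ArCH2O)propanoate
Conditions: PMe3 (5 mol %), 4 (1.5 equiv), THF, rt
Reagents that add atoms: none
Why: Phosphine-catalysed oxa-Michael addition of the primary benzylic alcohol to the acrylate forms the C9'–O ether bond without stoichiometric alkoxide, which would otherwise threaten the aryl silyl ether.

Step 4
Reactants: 5 methyl 3-(ArCH2O)propanoate
Product: 6 3-(ArCH2O)propanoic acid
Conditions: LiOH·H2O (1.5 equiv), THF/H2O 3:1, 0 °C; then cold 1 M HCl to pH 3–4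
Reagents that add atoms: lithium hydroxide, [Li+].[OH-]
Why: Saponification of the unhindered methyl ester at 0 °C should be much faster than attack of hydroxide on the hindered aryl TIPS ether or retro-oxa-Michael elimination.

Step 5
Reactants: 6 3-(ArCH2O)propanoic acid; 7 (R)-4-benzyloxazolidin-2-one
Product: 9 (R)-4-benzyl-3-[3-(ArCH2O)propanoyl]oxazolidin-2-one, via mixed pivalic anhydride 8 (not isolated)
Conditions: PivCl, Et3N, THF, −20 °C; then 7, LiCl, −20 °C to rt
Reagents that add atoms: none
Why: N-Acylation of the auxiliary through the mixed pivalic anhydride with LiCl/Et3N is a standard one-pot procedure that avoids an acid chloride of the acid-sensitive, electron-rich benzyl ether.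

Step 6
Reactants: 9 N-acyl oxazolidinone; 2 ArCHO
Product: 12 (R)-4-benzyl-3-[(2R,3R)-3-Ar-3-hydroxy-2-(ArCH2OCH2)propanoyl]oxazolidin-2-one (syn adduct; C8' R and C7' R), via Z-boron enolate 10 (not isolated), via boron aldolate 11 (not isolated)
Conditions: Bu2BOTf, Et3N, CH2Cl2, −78 to 0 °C; 2, −78 to 0 °C; then pH 7 buffer, MeOH, H2O2, 0 °C
Reagents that add atoms: none
Why: In this Evans syn aldol reaction the Z-boron enolate reacts through a chair-like Zimmerman–Traxler transition state on the face left open by the benzyl group of the dipole-minimised (R)-auxiliary, which forms C7'–C8' and sets C7' (R) and C8' (R) syn, while the covalent boron enolate at low temperature should not expel the β-alkoxy group.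

Step 7
Reactants: 12 syn aldol adduct
Product: 14 (2R,3R)-3-Ar-3-hydroxy-2-(ArCH2OCH2)propanoic acid, via peroxy acid 13 (not isolated)
Conditions: LiOH, H2O2, THF/H2O, 0 °C; then aq Na2SO3; then cold 1 M HCl to pH 3–4
Reagents that add atoms: hydrogen peroxide (acting as LiOOH), OO
Why: Hydroperoxide attacks the exocyclic imide carbonyl selectively, which is fast for β-hydroxy imides, and sulfite reduces the resulting peroxy acid to the acid without epimerisation at C8' or retro-aldol cleavage at 0 °C.

Step 8
Reactants: 14 β-hydroxy acid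
Product: 16 (2R,3R)-3-Ar-3-(triethylsilyloxy)-2-(ArCH2OCH2)propanoic acid, via silyl ester silyl ether 15 (not isolated)
Conditions: TESCl (2.5 equiv), imidazole, DMF, 0 °C to rt; then NaHCO3, MeOH/H2O, rt; mild acidic work-up
Reagents that add atoms: triethylsilyl chloride, CC[Si](Cl)(CC)CC
Why: Exhaustive silylation followed by selective hydrolysis of the far more labile silyl ester leaves only the C7' hydroxyl capped, which keeps it out of the carboxyl activation of the next step.

Step 9
Reactants: 16 O-TES acid; 17 (trimethylsilyl)diazomethane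
Product: 19 (3R,4R)-4-Ar-1-diazo-4-(triethylsilyloxy)-3-(ArCH2OCH2)butan-2-one, via isobutyl carbonic anhydride 18 (not isolated)
Conditions: iBuOCOCl, Et3N, THF, −20 °C; then 17 (2 equiv), MeCN, 0 °C to rt
Reagents that add atoms: none
Why: The mixed carbonic anhydride C-acylates the nucleophilic diazo carbon and the silyl group is then lost from carbon to give the terminal α-diazoketone (first stage of an Arndt–Eistert sequence), which brings in C9 without any base strong enough to epimerise C8'.

Step 10
Reactants: 19 O-TES diazoketone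
Product: 20 (3R,4R)-4-Ar-1-diazo-4-hydroxy-3-(ArCH2OCH2)butan-2-one
Conditions: PPTS (0.1 equiv), MeOH/CH2Cl2, 0 °C
Reagents that add atoms: none
Why: Mildly acidic methanolysis removes the secondary TES ether, while the acceptor-stabilised diazoketone, the aryl TIPS ethers and the benzyl ether should tolerate pyridinium-level acidity at 0 °C.

Step 11
Reactants: 20 β-hydroxy diazoketone
Product: 22 (4S,5R)-5-Ar-4-(ArCH2OCH2)dihydrofuran-3(2H)-one (trans), via cis-furanone 21 (not isolated)
Conditions: Rh2(OAc)4 (1 mol %), CH2Cl2, rt; then DBU (0.2 equiv), 0 °C to rt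
Reagents that add atoms: none
Why: The rhodium carbenoid of the terminal diazoketone is captured by the C7' hydroxyl (intramolecular O–H insertion, an established entry to tetrahydrofuran-3-ones), closing ring A at O–C9 with retention at C7' and C8', and catalytic DBU then equilibrates C8' α to the ketone to the more stable trans isomer (C8' S), so that C7' alone carries the absolute configuration.

Step 12
Reactants: 22 trans-furanone
Product: 23 (7S,8R,7'R,8'S)-4,4'-bis-O-triisopropylsilyl-8-hydroxy precursor of the target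
Conditions: hν (medium-pressure Hg lamp, Pyrex filter, > 300 nm), degassed benzene (0.01 M), rt
Reagents that add atoms: none
Why: Excitation of the C8 ketone to its n,π* state (the silylated guaiacyl rings are transparent above 300 nm) is followed by 1,6-hydrogen transfer from the vanillyl ether C7–H through a seven-membered transition state, and the resulting 1,5-biradical (C8 hydroxyalkyl carbon and C7 benzylic α-oxy carbon) collapses by radical recombination to the C7–C8 bond. The closest known reaction type is the Norrish–Yang δ-hydrogen abstraction and cyclisation of β-(benzyloxy) ketones to 3-hydroxytetrahydrofurans, which is established for 4-(arylmethoxymethyl)dihydrofuran-3-ones of this kind. Ring B (C8–C7–O–C9'–C8') closes by 1,5-biradical coupling to a five-membered ring, not by a polar exo or endo attack, and this completes the cis-fused 3,7-dioxabicyclo[3.3.0]octane. C8 (R) is controlled by C8', because the short C9'–O tether can reach only its own face of C8 and so places the hydroxyl cis to H8'; C7 (S) is controlled by the preference of the aryl group on the C7 radical for the convex exo side away from ring A, and thus by C8' and C7' together. The step needs δ-abstraction to win over α-cleavage and needs the exo orientation at C7: the γ-position is the ether oxygen, so no γ-hydrogen is available for the usual abstraction and fragmentation, the benzylic α-oxy C7–H is the weakest bond within reach, C7'–H is held in ring A where only a strained transition state could reach it, and dilute degassed benzene suppresses quenching and intermolecular hydrogen transfer.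

Step 13
Reactants: 23 bis-TIPS 8-hydroxy precursor of the target
Product: 24 (7S,8R,7'R,8'S)-4,4'-bis-O-triisopropylsilyl derivative of the target
Conditions: Ac2O, DMAP (1 equiv), Et3N, CH2Cl2, rt to 40 °C
Reagents that add atoms: acetic anhydride, CC(=O)OC(C)=O
Why: DMAP-mediated acyl transfer is strong enough to acetylate the hindered tertiary bridgehead alcohol, and the aryl TIPS ethers and cyclic benzylic ethers are stable to these basic conditions.

Step 14
Reactants: 24 bis-TIPS derivative of the target
Product: 25 target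
Conditions: Bu4NF, AcOH (1:1, 2.5 equiv), THF, 0 °C
Reagents that add atoms: none
Why: Fluoride cleaves both aryl Si–O bonds, and the acetic acid buffer keeps the liberated phenols protonated, so that neither quinone-methide opening of the benzylic ethers at C7 and C7' nor cleavage or migration of the tertiary acetate should occur.

**Compound list**

1 | vanillin | COc1cc(C=O)ccc1O | starting material
2 | 4-(triisopropylsilyloxy)-3-methoxybenzaldehyde | COc1cc(C=O)ccc1O[Si](C(C)C)(C(C)C)C(C)C | intermediate
3 | [4-(triisopropylsilyloxy)-3-methoxyphenyl]methanol | COc1cc(CO)ccc1O[Si](C(C)C)(C(C)C)C(C)C | intermediate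
4 | methyl acrylate | C=CC(=O)OC | starting material
5 | methyl 3-[(4-triisopropylsilyloxy-3-methoxybenzyl)oxy]propanoate | COC(=O)CCOCc1ccc(O[Si](C(C)C)(C(C)C)C(C)C)c(OC)c1 | intermediate
6 | 3-[(4-triisopropylsilyloxy-3-methoxybenzyl)oxy]propanoic acid | OC(=O)CCOCc1ccc(O[Si](C(C)C)(C(C)C)C(C)C)c(OC)c1 | intermediate
7 | (R)-4-benzyloxazolidin-2-one | O=C1N[C@H](Cc2ccccc2)CO1 | starting material
8 | mixed anhydride of 6 with pivalic acid | CC(C)(C)C(=O)OC(=O)CCOCc1ccc(O[Si](C(C)C)(C(C)C)C(C)C)c(OC)c1 | intermediate (not isolated)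
9 | (R)-4-benzyl-3-{3-[(4-triisopropylsilyloxy-3-methoxybenzyl)oxy]propanoyl}oxazolidin-2-one | O=C(CCOCc1ccc(O[Si](C(C)C)(C(C)C)C(C)C)c(OC)c1)N1[C@H](Cc2ccccc2)COC1=O | intermediate
10 | Z-dibutylboron enolate of 9 | CCCCB(CCCC)O/C(=C\COCc1ccc(O[Si](C(C)C)(C(C)C)C(C)C)c(OC)c1)N1[C@H](Cc2ccccc2)COC1=O | intermediate (not isolated)
11 | O-dibutylboryl aldolate of 12 | O=C([C@H](COCc1ccc(O[Si](C(C)C)(C(C)C)C(C)C)c(OC)c1)[C@@H](OB(CCCC)CCCC)c1ccc(O[Si](C(C)C)(C(C)C)C(C)C)c(OC)c1)N1[C@H](Cc2ccccc2)COC1=O | intermediate (not isolated)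
12 | syn aldol adduct, (R)-4-benzyl-3-[(2R,3R)-3-Ar-3-hydroxy-2-(ArCH2OCH2)propanoyl]oxazolidin-2-one | O=C([C@H](COCc1ccc(O[Si](C(C)C)(C(C)C)C(C)C)c(OC)c1)[C@@H](O)c1ccc(O[Si](C(C)C)(C(C)C)C(C)C)c(OC)c1)N1[C@H](Cc2ccccc2)COC1=O | intermediate
13 | (2R,3R)-3-Ar-3-hydroxy-2-(ArCH2OCH2)propaneperoxoic acid | OOC(=O)[C@H](COCc1ccc(O[Si](C(C)C)(C(C)C)C(C)C)c(OC)c1)[C@@H](O)c1ccc(O[Si](C(C)C)(C(C)C)C(C)C)c(OC)c1 | intermediate (not isolated)
14 | (2R,3R)-3-Ar-3-hydroxy-2-(ArCH2OCH2)propanoic acid | OC(=O)[C@H](COCc1ccc(O[Si](C(C)C)(C(C)C)C(C)C)c(OC)c1)[C@@H](O)c1ccc(O[Si](C(C)C)(C(C)C)C(C)C)c(OC)c1 | intermediate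
15 | triethylsilyl (2R,3R)-3-Ar-3-(triethylsilyloxy)-2-(ArCH2OCH2)propanoate | CC[Si](CC)(CC)OC(=O)[C@H](COCc1ccc(O[Si](C(C)C)(C(C)C)C(C)C)c(OC)c1)[C@@H](O[Si](CC)(CC)CC)c1ccc(O[Si](C(C)C)(C(C)C)C(C)C)c(OC)c1 | intermediate (not isolated)
16 | (2R,3R)-3-Ar-3-(triethylsilyloxy)-2-(ArCH2OCH2)propanoic acid | OC(=O)[C@H](COCc1ccc(O[Si](C(C)C)(C(C)C)C(C)C)c(OC)c1)[C@@H](O[Si](CC)(CC)CC)c1ccc(O[Si](C(C)C)(C(C)C)C(C)C)c(OC)c1 | intermediate
17 | (trimethylsilyl)diazomethane | C[Si](C)(C)C=[N+]=[N-] | starting material
18 | isobutyl carbonic mixed anhydride of 16 | CC(C)COC(=O)OC(=O)[C@H](COCc1ccc(O[Si](C(C)C)(C(C)C)C(C)C)c(OC)c1)[C@@H](O[Si](CC)(CC)CC)c1ccc(O[Si](C(C)C)(C(C)C)C(C)C)c(OC)c1 | intermediate (not isolated)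
19 | (3R,4R)-4-Ar-1-diazo-4-(triethylsilyloxy)-3-(ArCH2OCH2)butan-2-one | [N-]=[N+]=CC(=O)[C@H](COCc1ccc(O[Si](C(C)C)(C(C)C)C(C)C)c(OC)c1)[C@@H](O[Si](CC)(CC)CC)c1ccc(O[Si](C(C)C)(C(C)C)C(C)C)c(OC)c1 | intermediate
20 | (3R,4R)-4-Ar-1-diazo-4-hydroxy-3-(ArCH2OCH2)butan-2-one | [N-]=[N+]=CC(=O)[C@H](COCc1ccc(O[Si](C(C)C)(C(C)C)C(C)C)c(OC)c1)[C@@H](O)c1ccc(O[Si](C(C)C)(C(C)C)C(C)C)c(OC)c1 | intermediate
21 | (4R,5R)-5-Ar-4-(ArCH2OCH2)dihydrofuran-3(2H)-one (cis) | COc1cc([C@@H]2OCC(=O)[C@@H]2COCc3ccc(O[Si](C(C)C)(C(C)C)C(C)C)c(OC)c3)ccc1O[Si](C(C)C)(C(C)C)C(C)C | intermediate (not isolated)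
22 | (4S,5R)-5-Ar-4-(ArCH2OCH2)dihydrofuran-3(2H)-one (trans) | COc1cc([C@@H]2OCC(=O)[C@H]2COCc3ccc(O[Si](C(C)C)(C(C)C)C(C)C)c(OC)c3)ccc1O[Si](C(C)C)(C(C)C)C(C)C | intermediate
23 | (7S,8R,7'R,8'S)-4,4'-bis-O-triisopropylsilyl-8-hydroxy precursor of the target | COc1cc([C@@H]2OC[C@@]3(O)[C@H](c4ccc(O[Si](C(C)C)(C(C)C)C(C)C)c(OC)c4)OC[C@@H]23)ccc1O[Si](C(C)C)(C(C)C)C(C)C | intermediate
24 | (7S,8R,7'R,8'S)-4,4'-bis-O-triisopropylsilyl derivative of the target | COc1cc([C@@H]2OC[C@@]3(OC(C)=O)[C@H](c4ccc(O[Si](C(C)C)(C(C)C)C(C)C)c(OC)c4)OC[C@@H]23)ccc1O[Si](C(C)C)(C(C)C)C(C)C | intermediate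
25 | target | COc1cc([C@@H]2OC[C@@]3(OC(C)=O)[C@H](c4ccc(O)c(OC)c4)OC[C@@H]23)ccc1O | target

**Step count and risks**

Total step count: 14. Longest linear sequence: 14 steps (1 to 25); aldehyde 2 is used a second time in step 6, and 4, 7 and 17 are bought.

Steps most likely to fail:

1. Step 12. The excited α-alkoxy ketone may undergo α-cleavage faster than hydrogen transfer, the biradical may return the hydrogen, or ring B may close with the C7 aryl on the concave face. The fallback sets out from 22 (with 3 as the source of the benzylidene unit) and comes back at 23. Alcohol 3 and PPh3·HBr in MeCN would give (4-triisopropylsilyloxy-3-methoxybenzyl)triphenylphosphonium bromide F1. Its ylide (KOtBu, THF, −78 °C to rt) would convert ketone 22 by Wittig olefination to the C8=C7 benzylidene tetrahydrofuran F2, as either alkene isomer. OsO4 (cat.) with NMO would add both oxygens from the ring face anti to the C9' side chain and give the C7,C8-diol F3 with the C8 hydroxyl trans to C9'. CSA in wet CH2Cl2 would then ionise the electron-rich benzylic C7–OH, the C9' ether oxygen would capture the cation in a five-membered closure, and loss of the vanillyl group from the oxonium ion (debenzylative cycloetherification) would give 23, with the aryl group free to take the exo position.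

2. Step 11. The carbenoid may be intercepted by the C9' ether oxygen (oxonium ylide and benzyl shift) instead of the hydroxyl, and the DBU equilibration may trigger β-elimination of the vanillyloxy group. The fallback sets out from 20 and comes back at 22. One equivalent of anhydrous HCl in Et2O at −40 °C would convert the diazoketone to the chloromethyl ketone F4. K2CO3 with NaI (cat.) in MeCN would then close ring A by intramolecular Williamson etherification (5-exo-tet, hydroxyl onto the α-chloroketone) and equilibrate C8' in the same flask to give 22.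

3. Step 9. Acylation of the weakly nucleophilic diazoalkane by the hindered α-branched mixed anhydride may be slow or misdirected to the carbonate carbonyl. The fallback sets out from 12 and comes back at 22, bypassing steps 7 to 11. Transamination of the aldol adduct with AlMe3 and MeONHMe·HCl (CH2Cl2, −20 to 0 °C) would give the β-hydroxy Weinreb amide F5. Chloromethyllithium generated in the flask (ICH2Cl, MeLi·LiBr, THF, −78 °C, in excess so that the hydroxyl is carried as its lithium alkoxide) would give the chloromethyl ketone F4, which would be cyclised and equilibrated with K2CO3 and NaI as above to 22.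

**Further compounds**

F1 | step 12 | (4-triisopropylsilyloxy-3-methoxybenzyl)triphenylphosphonium bromide | COc1cc(C[P+](c2ccccc2)(c2ccccc2)c2ccccc2)ccc1O[Si](C(C)C)(C(C)C)C(C)C.[Br-]
F2 | step 12 | (4S,5R)-5-Ar-3-(Ar-methylidene)-4-(ArCH2OCH2)tetrahydrofuran, alkene geometry not fixed | COc1cc([C@@H]2OCC(=Cc3ccc(O[Si](C(C)C)(C(C)C)C(C)C)c(OC)c3)[C@H]2COCc3ccc(O[Si](C(C)C)(C(C)C)C(C)C)c(OC)c3)ccc1O[Si](C(C)C)(C(C)C)C(C)C
F3 | step 12 | 5-Ar-3-[Ar(hydroxy)methyl]-4-(ArCH2OCH2)tetrahydrofuran-3-ol, C8 hydroxyl trans to C9', C7 not fixed | COc1cc([C@@H]2OC[C@@](O)(C(O)c3ccc(O[Si](C(C)C)(C(C)C)C(C)C)c(OC)c3)[C@H]2COCc3ccc(O[Si](C(C)C)(C(C)C)C(C)C)c(OC)c3)ccc1O[Si](C(C)C)(C(C)C)C(C)C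
F4 | step 11 | (3R,4R)-4-Ar-1-chloro-4-hydroxy-3-(ArCH2OCH2)butan-2-one | ClCC(=O)[C@H](COCc1ccc(O[Si](C(C)C)(C(C)C)C(C)C)c(OC)c1)[C@@H](O)c1ccc(O[Si](C(C)C)(C(C)C)C(C)C)c(OC)c1
F5 | step 9 | (2R,3R)-3-Ar-3-hydroxy-N-methoxy-N-methyl-2-(ArCH2OCH2)propanamide | CON(C)C(=O)[C@H](COCc1ccc(O[Si](C(C)C)(C(C)C)C(C)C)c(OC)c1)[C@@H](O)c1ccc(O[Si](C(C)C)(C(C)C)C(C)C)c(OC)c1
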